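**Plan**

1. Labels: ring A is the central benzene that carries both dihydrofurans; ring B is the resorcinol ring fused to the seven-membered ring; the west furan is the dihydrofuran whose C3 is a carbon of the seven-membered ring; the east furan is the other one.
2. Retrosynthesis: after the seven phenols, each furan is cut at O–C2 and C2–C3 (an o-quinone methide on ring A plus a 4-methoxybenzyl sulfur ylide). The east C3–ring A bond is then cut (aryl Grignard plus aldehyde), and the west C3 becomes the ketone carbon of a dibenzocycloheptanone.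
3. Feature for the key cut: ring B shows, from the fusion carbon on the ketone to the fusion carbon on the methine, CH, C–OMe, CH, C–OSi. These are C5, C4 and C3 of a 4-methoxy-2-pyrone plus the oxygen-bearing carbon of a silyl ynol ether, and the fusion carbons are pyrone C6 and the inner alkyne carbon. Cutting the two ring-B bonds of a pyrone–alkyne Diels–Alder reaction (with CO2 put back) opens ring B and the seven-membered ring together.
4. Forward order: Evans benzylation (methine), Corey–Fuchs alkyne, double iodination of ring A, silyl ynol ether, aryl Grignard plus pyrone aldehyde, ketone, cycloaddition (ring B and seven-membered ring), west furan, east furan from the second iodide, deprotection.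
5. Stereochemistry: the methine (S) comes from (S)-4-benzyloxazolidin-2-one. The west furan (2S,3S) comes from ylide attack anti to the methine aryl group, reinforced by the (1R,4R,5R)-isothiocineole ylide. The east furan (2R,3R) comes from the (1S,4S,5S)-isothiocineole ylide. Both furans are trans through the annulation.

Key step: step 12

Remark (assumption): both enantiomers of isothiocineole are taken as purchasable, and their 4-methoxybenzyl ylides are taken to add to quinone methides with the facial sense of their aldehyde epoxidations (exo-alkylated sulfonium, aryl group syn to the sulfur lone pair, attack away from the gem-dimethyl carbon); if a model annulation shows the opposite sense, the two enantiomeric sulfides change places.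

**Route**

Step 1
Reactants: 1 4-methoxyphenylacetic acid; 2 (S)-4-benzyloxazolidin-2-one
Product: 4 (S)-4-benzyl-3-[(4-methoxyphenyl)acetyl]oxazolidin-2-one, via mixed pivalic anhydride 3 (not isolated)
Conditions: t-BuCOCl, Et3N, THF, −20 °C; then 2, LiCl, −20 °C → rt
Reagents that add atoms: none
Why: N-acylation of the oxazolidinone by a mixed anhydride (LiCl-assisted) is the standard entry to Evans imides and forms no stereocentre.

Step 2
Reactants: 4 (S)-4-benzyl-3-[(4-methoxyphenyl)acetyl]oxazolidin-2-one; 5 3,5-bis(benzyloxy)benzyl bromide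
Product: 7 (S)-4-benzyl-3-[(2S)-3-[3,5-bis(benzyloxy)phenyl]-2-(4-methoxyphenyl)propanoyl]oxazolidin-2-one, via sodium Z-enolate 6 (not isolated)
Conditions: NaN(SiMe3)2, THF, −78 °C; 5, −78 → −45 °C
Reagents that add atoms: none
Why: Evans asymmetric alkylation, in which the chelated Z-enolate is benzylated on the face opposite the benzyl group of the (S)-auxiliary, should set the (2S) centre that becomes the ring methine of the target.

Step 3
Reactants: 7 alkylated imide
Product: 8 (2S)-3-[3,5-bis(benzyloxy)phenyl]-2-(4-methoxyphenyl)propan-1-ol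
Conditions: LiBH4, MeOH (1 equiv), Et2O, 0 °C
Reagents that add atoms: none
Why: Reductive cleavage of the Evans auxiliary with LiBH4 attacks the exocyclic carbonyl faster than the α-aryl centre can enolise, so the alcohol should keep its configuration.

Step 4
Reactants: 8 primary alcohol
Product: 9 (2S)-3-[3,5-bis(benzyloxy)phenyl]-2-(4-methoxyphenyl)propanal
Conditions: Dess–Martin periodinane, CH2Cl2, 0 °C; crude aldehyde used at once
Reagents that add atoms: none
Why: Dess–Martin oxidation is fast and non-basic, which should keep the enolisable α-aryl aldehyde configurationally intact if it is carried on without chromatography.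

Step 5
Reactants: 9 aldehyde
Product: 10 (3R)-4-[3,5-bis(benzyloxy)phenyl]-1,1-dibromo-3-(4-methoxyphenyl)but-1-ene
Conditions: CBr4, PPh3, 2,6-lutidine, CH2Cl2, 0 °C
Reagents that add atoms: carbon tetrabromide, BrC(Br)(Br)Br
Why: Ramirez dibromo-olefination (first stage of the Corey–Fuchs sequence) is a Wittig reaction of a non-basic ylide that should consume the aldehyde before it epimerises; the descriptor changes only through the priority rules.

Step 6
Reactants: 10 dibromoalkene
Product: 12 (3R)-4-[3,5-bis(benzyloxy)phenyl]-3-(4-methoxyphenyl)but-1-yne, via lithium acetylide 11 (not isolated)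
Conditions: n-BuLi (2.1 equiv), THF, −78 °C; then H2O
Reagents that add atoms: none
Why: Second stage of the Corey–Fuchs sequence (bromine–lithium exchange, α-elimination with Fritsch–Buttenberg–Wiechell hydride shift, deprotonation to the acetylide), which does not involve the sp3 methine.

Step 7
Reactants: 12 terminal alkyne
Product: 13 (3R)-4-[3,5-bis(benzyloxy)-2,6-diiodophenyl]-3-(4-methoxyphenyl)but-1-yne
Conditions: N-iodosuccinimide (2.1 equiv), CF3CO2H (cat.), MeCN, 0 °C → rt, dark
Reagents that add atoms: N-iodosuccinimide, O=C1CCC(=O)N1I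
Why: Electrophilic aromatic iodination should go to the two equivalent positions of the resorcinol diether ring that are ortho to one benzyloxy group and para to the other, far faster than to the anisyl ring or the alkyne, and placing the iodides only now keeps them away from the butyllithium of step 6.

Step 8
Reactants: 13 diiodo alkyne
Product: 16 (3S)-4-[3,5-bis(benzyloxy)-2,6-diiodophenyl]-3-(4-methoxyphenyl)-1-[(triisopropylsilyl)oxy]but-1-yne, via lithium acetylide 14 (not isolated), via lithium ynolate 15 (not isolated)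
Conditions: LiN(SiMe3)2, THF, −78 °C; t-BuOOLi (from t-BuOOH and LiN(SiMe3)2), −78 → 0 °C; i-Pr3SiOTf, −78 °C
Reagents that add atoms: tert-butyl hydroperoxide, CC(C)(C)OO; triisopropylsilyl trifluoromethanesulfonate, CC(C)[Si](OS(=O)(=O)C(F)(F)F)(C(C)C)C(C)C
Why: Oxidation of a lithium acetylide by lithium tert-butyl peroxide to the ynolate followed by O-silylation with a bulky silyl triflate is the established route to chromatographable silyl ynol ethers, and the amide base is used in place of butyllithium so that the aryl iodides are left alone.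

Step 9
Reactants: 17 4-methoxy-6-methyl-2H-pyran-2-one
Product: 18 4-methoxy-2-oxo-2H-pyran-6-carbaldehyde
Conditions: SeO2, 1,4-dioxane, 160 °C (sealed tube)
Reagents that add atoms: selenium dioxide, O=[Se]=O
Why: Riley oxidation of the vinylogously activated 6-methyl group to the aldehyde is a known reaction of this pyrone.

Step 10
Reactants: 16 silyl ynol ether; 18 pyrone aldehyde
Product: 20 6-{[4,6-bis(benzyloxy)-3-iodo-2-[(2S)-2-(4-methoxyphenyl)-4-[(triisopropylsilyl)oxy]but-3-yn-1-yl]phenyl](hydroxy)methyl}-4-methoxy-2H-pyran-2-one (both carbinol epimers), via arylmagnesium chloride 19 (not isolated)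
Conditions: i-PrMgCl·LiCl (1.05 equiv), THF, −20 °C; 18, −78 → −20 °C; aq. NH4Cl
Reagents that add atoms: none
Why: Iodine–magnesium exchange should take only one of the two equivalent iodides (the ring is deactivated once it carries magnesium), and the aryl Grignard reagent adds to the aldehyde, the most electrophilic site of 18, leaving the pyrone, the silyl ynol ether and the second iodide untouched; the carbinol centre is erased in step 11.

Step 11
Reactants: 20 carbinol
Product: 21 6-{4,6-bis(benzyloxy)-3-iodo-2-[(2S)-2-(4-methoxyphenyl)-4-[(triisopropylsilyl)oxy]but-3-yn-1-yl]benzoyl}-4-methoxy-2H-pyran-2-one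
Conditions: activated MnO2 (excess), CH2Cl2, rt
Reagents that add atoms: none
Why: The carbinol is benzylic and allylic at once, so neutral heterogeneous MnO2 oxidation should give the ketone without exposing the acid-labile ynol ether to acidic oxidant by-products.

Step 12
Reactants: 21 pyronyl aryl ketone tethered to the silyl ynol ether
Product: 23 (10S)-2,4-bis(benzyloxy)-1-iodo-7-methoxy-10-(4-methoxyphenyl)-9-[(triisopropylsilyl)oxy]-10,11-dihydro-5H-dibenzo[a,d]cyclohepten-5-one, via bridged lactone 22 (not isolated)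
Conditions: PhMe (0.005 M), 2,6-di-tert-butyl-4-methylphenol (cat.), 110 °C
Reagents that add atoms: none
Why: Intramolecular inverse-electron-demand Diels–Alder reaction of the 2-pyrone with the alkyne, followed by retro-[4+2] loss of CO2 from the 2-oxabicyclo[2.2.2]octadienone 22; the closest known reactions are thermal pyrone–alkyne cycloaddition/decarboxylations and the additions of ynamines and alkoxyalkynes to electron-poor pyrones. The nucleophilic inner carbon of the ynol ether bonds to the electrophilic C6 of the 6-aroylpyrone and the oxygen-bearing alkyne carbon bonds to C3, the enol-ether β-carbon of the 4-methoxypyrone, so both polarities are matched and an asynchronous or even stepwise path leads to the same adduct. Ring B closes as a six-membered carbocycle in the [4+2] mode, and the seven-membered ring closes in the same event in the fused mode, because the five-atom tether (ketone carbon, two carbons of ring A, CH2, CH) joins pyrone C6 to the alkyne carbon that bonds to it. No stereocentre is formed, since the two bridgeheads of 22 are erased on aromatisation and either diastereomeric adduct gives 23. The selectivity needed is regiochemical and is fixed by the tether, the only arrangement in which the alkyne spans C3 and C6, while the aryl ketone restricts the rotamers of the tether and holds the alkyne over the pyrone. The methine set in step 2 is not acidic under neutral thermal conditions and should be carried through unchanged.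

Step 13
Reactants: 23 dibenzocycloheptanone
Product: 24 (10S)-2-(benzyloxy)-4-hydroxy-1-iodo-7-methoxy-10-(4-methoxyphenyl)-9-[(triisopropylsilyl)oxy]-10,11-dihydro-5H-dibenzo[a,d]cyclohepten-5-one
Conditions: BCl3 (1.1 equiv), CH2Cl2, −78 °C; then H2O
Reagents that add atoms: none
Why: Chelation-controlled ether cleavage, in which BCl3 bridges the ketone and the ortho benzyloxy oxygen, should remove only that benzyl group at low temperature and leave the para benzyl ether, the methyl ethers and the silyl ether.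

Step 14
Reactants: 24 ortho-hydroxy ketone
Product: 26 (10S)-2-(benzyloxy)-1-iodo-7-methoxy-10-(4-methoxyphenyl)-5-(4-methylbenzenesulfonyl)-9-[(triisopropylsilyl)oxy]-10,11-dihydro-5H-dibenzo[a,d]cyclohepten-4-ol (both C5 epimers), via benzhydrol 25 (not isolated)
Conditions: NaBH4, THF–MeOH, 0 °C → rt; then p-TolSO2Na, HCO2H–H2O, rt
Reagents that add atoms: sodium p-toluenesulfinate, Cc1ccc(S(=O)[O-])cc1.[Na+]
Why: Borohydride reduction gives a labile ortho-hydroxybenzhydrol that ionises in formic acid and is captured at carbon by sulfinate (SN1 substitution), giving the 2-(sulfonylmethyl)phenol type of o-quinone methide precursor whose sulfone carbon becomes planar again in step 16.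

Step 15
Reactants: 27 (1R,4R,5R)-isothiocineole [(1R,4R,5R)-4,7,7-trimethyl-6-thiabicyclo[3.2.1]octane]; 28 4-methoxybenzyl alcohol
Product: 29 (1R,4R,5R)-6-(4-methoxybenzyl)-4,7,7-trimethyl-6-thiabicyclo[3.2.1]octan-6-ium tetrafluoroborate (benzyl group exo on sulfur)
Conditions: HBF4·OEt2, CH2Cl2, 0 °C → rt
Reagents that add atoms: tetrafluoroboric acid, [H+].F[B-](F)(F)F
Why: Acid-promoted S-alkylation of the sulfide by the electron-rich benzylic alcohol (SN1 through the 4-methoxybenzyl cation) should occur on the exposed exo lone pair of the bicyclic sulfide and give one sulfonium diastereomer.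

Step 16
Reactants: 26 west sulfone; 29 (1R,4R,5R)-sulfonium salt
Product: 31 west-furan iodide (the oxygen on C4 and C5 of the dibenzocycloheptene joined through CH(4-methoxyphenyl): trans-2,3-dihydrobenzofuran, (2S,3S); methine (S); ring A keeps OBn and I, ring B OMe and OSi(i-Pr)3), via ring quinone methide 30 (not isolated)
Conditions: Cs2CO3, MeCN–CH2Cl2, 0 °C → rt
Reagents that add atoms: none
Why: Formal [4+1] annulation of an o-quinone methide with a sulfur ylide (conjugate addition, then 5-exo-tet displacement of the sulfide by the phenoxide, trans-selective): the ylide should add to the ring carbon on the face away from the pseudo-axial anisyl group of the seven-membered ring (held axial by the neighbouring silyloxy group of ring B), giving (3S), and the (1R,4R,5R)-sulfide is the enantiomer expected to deliver the (2S) carbon, so substrate and reagent control agree.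

Step 17
Reactants: 31 west-furan iodide; 32 3,5-dimethoxybenzaldehyde
Product: 35 east sulfone (31 with the iodine replaced by CH(3,5-dimethoxyphenyl)(4-methylbenzenesulfonyl); both epimers at that carbon; OBn retained), via arylmagnesium chloride 33 (not isolated), via benzhydrol 34 (not isolated)
Conditions: i-PrMgCl·LiCl, THF, 0 °C → rt; 32, −40 → 0 °C; then p-TolSO2Na, HCO2H–H2O, rt
Reagents that add atoms: sodium p-toluenesulfinate, Cc1ccc(S(=O)[O-])cc1.[Na+]
Why: Iodine–magnesium exchange at the remaining iodide and Grignard addition to the aldehyde place the east benzylic carbon on ring A regiospecifically, and the electron-rich benzhydrol is converted in the acidic quench into its sulfone by SN1 capture of sulfinate.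

Step 18
Reactants: 35 east sulfone benzyl ether
Product: 36 east sulfone phenol (35 with OH in place of OBn)
Conditions: H2 (1 atm), Pd/C, EtOAc, rt
Reagents that add atoms: none
Why: Hydrogenolysis of the aryl benzyl ether is possible now that no aryl iodide remains, and it should unmask the phenol ortho to the sulfonyl-bearing carbon faster than the cyclic benzylic ether, the sulfone or the silyl ether react.

Step 19
Reactants: 37 (1S,4S,5S)-isothiocineole; 28 4-methoxybenzyl alcohol
Product: 38 (1S,4S,5S)-6-(4-methoxybenzyl)-4,7,7-trimethyl-6-thiabicyclo[3.2.1]octan-6-ium tetrafluoroborate (benzyl group exo on sulfur)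
Conditions: HBF4·OEt2, CH2Cl2, 0 °C → rt
Reagents that add atoms: tetrafluoroboric acid, [H+].F[B-](F)(F)F
Why: The same acid-promoted SN1 S-alkylation as in step 15, applied to the enantiomeric sulfide.

Step 20
Reactants: 36 east sulfone phenol; 38 (1S,4S,5S)-sulfonium salt
Product: 40 hexamethyl ether silyl ether of the target (methine S; west furan 2S,3S; east furan 2R,3R), via exocyclic quinone methide 39 (not isolated)
Conditions: Cs2CO3, MeCN–CH2Cl2, 0 °C → rt
Reagents that add atoms: none
Why: The same sulfur-ylide [4+1] annulation on the exocyclic o-quinone methide, whose faces no nearby stereocentre distinguishes, so the (1S,4S,5S)-sulfonium ylide is relied on to set the (2R) carbon (reagent control) and the trans-selective addition and ring closure to set (3R).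

Step 21
Reactants: 40 silyl ether
Product: 41 hexamethyl ether of the target with the free ring-B phenol
Conditions: n-Bu4NF, THF, 0 °C; aq. NH4Cl
Reagents that add atoms: none
Why: Fluoride-induced cleavage of the aryl silyl ether (Si–F bond formation) leaves only methyl ethers for the last step.

Step 22
Reactants: 41 hexamethyl ether
Product: 42 target heptaphenol CNP0136963.1
Conditions: BBr3 (excess), CH2Cl2, −78 °C → rt; then H2O
Reagents that add atoms: none
Why: Lewis acid demethylation of aryl methyl ethers with BBr3 is the usual last step for methylated resveratrol oligomers; no carbon stereocentre is touched, and the trans dihydrobenzofurans are the thermodynamically preferred isomers should a benzylic C–O bond ionise reversibly.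

**Compound list**

1 | 4-methoxyphenylacetic acid | COc1ccc(CC(=O)O)cc1 | starting material
2 | (S)-4-benzyloxazolidin-2-one | O=C1N[C@@H](Cc2ccccc2)CO1 | starting material
3 | (4-methoxyphenyl)acetic pivalic anhydride (not isolated) | COc1ccc(CC(=O)OC(=O)C(C)(C)C)cc1 | intermediate
4 | (S)-4-benzyl-3-[(4-methoxyphenyl)acetyl]oxazolidin-2-one | COc1ccc(CC(=O)N2[C@@H](Cc3ccccc3)COC2=O)cc1 | intermediate
5 | 3,5-bis(benzyloxy)benzyl bromide | BrCc1cc(OCc2ccccc2)cc(OCc2ccccc2)c1 | starting material
6 | sodium Z-enolate of 4 (not isolated) | COc1ccc(/C=C(\[O-])N2[C@@H](Cc3ccccc3)COC2=O)cc1.[Na+] | intermediate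
7 | (S)-4-benzyl-3-[(2S)-3-[3,5-bis(benzyloxy)phenyl]-2-(4-methoxyphenyl)propanoyl]oxazolidin-2-one | COc1ccc([C@@H](C(=O)N2[C@@H](Cc3ccccc3)COC2=O)Cc2cc(OCc3ccccc3)cc(OCc3ccccc3)c2)cc1 | intermediate
8 | (2S)-3-[3,5-bis(benzyloxy)phenyl]-2-(4-methoxyphenyl)propan-1-ol | COc1ccc([C@@H](CO)Cc2cc(OCc3ccccc3)cc(OCc3ccccc3)c2)cc1 | intermediate
9 | (2S)-3-[3,5-bis(benzyloxy)phenyl]-2-(4-methoxyphenyl)propanal | COc1ccc([C@@H](C=O)Cc2cc(OCc3ccccc3)cc(OCc3ccccc3)c2)cc1 | intermediate
10 | (3R)-4-[3,5-bis(benzyloxy)phenyl]-1,1-dibromo-3-(4-methoxyphenyl)but-1-ene | COc1ccc([C@@H](C=C(Br)Br)Cc2cc(OCc3ccccc3)cc(OCc3ccccc3)c2)cc1 | intermediate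
11 | lithium acetylide of 12 (not isolated) | COc1ccc([C@@H](C#C[Li])Cc2cc(OCc3ccccc3)cc(OCc3ccccc3)c2)cc1 | intermediate
12 | (3R)-4-[3,5-bis(benzyloxy)phenyl]-3-(4-methoxyphenyl)but-1-yne | COc1ccc([C@@H](C#C)Cc2cc(OCc3ccccc3)cc(OCc3ccccc3)c2)cc1 | intermediate
13 | (3R)-4-[3,5-bis(benzyloxy)-2,6-diiodophenyl]-3-(4-methoxyphenyl)but-1-yne | COc1ccc([C@@H](C#C)Cc2c(I)c(OCc3ccccc3)cc(OCc3ccccc3)c2I)cc1 | intermediate
14 | lithium acetylide of 13 (not isolated) | COc1ccc([C@@H](C#C[Li])Cc2c(I)c(OCc3ccccc3)cc(OCc3ccccc3)c2I)cc1 | intermediate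
15 | lithium (3S)-4-[3,5-bis(benzyloxy)-2,6-diiodophenyl]-3-(4-methoxyphenyl)but-1-yn-1-olate (not isolated) | COc1ccc([C@@H](C#CO[Li])Cc2c(I)c(OCc3ccccc3)cc(OCc3ccccc3)c2I)cc1 | intermediate
16 | (3S)-4-[3,5-bis(benzyloxy)-2,6-diiodophenyl]-3-(4-methoxyphenyl)-1-[(triisopropylsilyl)oxy]but-1-yne | COc1ccc([C@@H](C#CO[Si](C(C)C)(C(C)C)C(C)C)Cc2c(I)c(OCc3ccccc3)cc(OCc3ccccc3)c2I)cc1 | intermediate
17 | 4-methoxy-6-methyl-2H-pyran-2-one | COC1=CC(=O)OC(C)=C1 | starting material
18 | 4-methoxy-2-oxo-2H-pyran-6-carbaldehyde | COC1=CC(=O)OC(C=O)=C1 | intermediate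
19 | arylmagnesium chloride from 16, MgCl in place of one iodine (not isolated) | COc1ccc([C@@H](C#CO[Si](C(C)C)(C(C)C)C(C)C)Cc2c(I)c(OCc3ccccc3)cc(OCc3ccccc3)c2[Mg]Cl)cc1 | intermediate
20 | 6-{[4,6-bis(benzyloxy)-3-iodo-2-[(2S)-2-(4-methoxyphenyl)-4-[(triisopropylsilyl)oxy]but-3-yn-1-yl]phenyl](hydroxy)methyl}-4-methoxy-2H-pyran-2-one (both carbinol epimers) | COc1ccc([C@@H](C#CO[Si](C(C)C)(C(C)C)C(C)C)Cc2c(I)c(OCc3ccccc3)cc(OCc3ccccc3)c2C(O)C2=CC(OC)=CC(=O)O2)cc1 | intermediate
21 | 6-{4,6-bis(benzyloxy)-3-iodo-2-[(2S)-2-(4-methoxyphenyl)-4-[(triisopropylsilyl)oxy]but-3-yn-1-yl]benzoyl}-4-methoxy-2H-pyran-2-one | COc1ccc([C@@H](C#CO[Si](C(C)C)(C(C)C)C(C)C)Cc2c(I)c(OCc3ccccc3)cc(OCc3ccccc3)c2C(=O)C2=CC(OC)=CC(=O)O2)cc1 | intermediate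
22 | bridged lactone, the 2-oxabicyclo[2.2.2]octa-5,7-dien-3-one from addition of the alkyne across pyrone C3 and C6 of 21 (bridgeheads unassigned; not isolated) | COc1ccc([C@@H]2Cc3c(I)c(OCc4ccccc4)cc(OCc4ccccc4)c3C(=O)C34OC(=O)C(C(OC)=C3)C(O[Si](C(C)C)(C(C)C)C(C)C)=C24)cc1 | intermediate
23 | (10S)-2,4-bis(benzyloxy)-1-iodo-7-methoxy-10-(4-methoxyphenyl)-9-[(triisopropylsilyl)oxy]-10,11-dihydro-5H-dibenzo[a,d]cyclohepten-5-one | COc1ccc([C@@H]2Cc3c(I)c(OCc4ccccc4)cc(OCc4ccccc4)c3C(=O)c3cc(OC)cc(O[Si](C(C)C)(C(C)C)C(C)C)c32)cc1 | intermediate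
24 | (10S)-2-(benzyloxy)-4-hydroxy-1-iodo-7-methoxy-10-(4-methoxyphenyl)-9-[(triisopropylsilyl)oxy]-10,11-dihydro-5H-dibenzo[a,d]cyclohepten-5-one | COc1ccc([C@@H]2Cc3c(I)c(OCc4ccccc4)cc(O)c3C(=O)c3cc(OC)cc(O[Si](C(C)C)(C(C)C)C(C)C)c32)cc1 | intermediate
25 | (10S)-2-(benzyloxy)-1-iodo-7-methoxy-10-(4-methoxyphenyl)-9-[(triisopropylsilyl)oxy]-10,11-dihydro-5H-dibenzo[a,d]cycloheptene-4,5-diol (both C5 epimers; not isolated) | COc1ccc([C@@H]2Cc3c(I)c(OCc4ccccc4)cc(O)c3C(O)c3cc(OC)cc(O[Si](C(C)C)(C(C)C)C(C)C)c32)cc1 | intermediate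
26 | (10S)-2-(benzyloxy)-1-iodo-7-methoxy-10-(4-methoxyphenyl)-5-(4-methylbenzenesulfonyl)-9-[(triisopropylsilyl)oxy]-10,11-dihydro-5H-dibenzo[a,d]cyclohepten-4-ol (both C5 epimers) | COc1ccc([C@@H]2Cc3c(I)c(OCc4ccccc4)cc(O)c3C(S(=O)(=O)c3ccc(C)cc3)c3cc(OC)cc(O[Si](C(C)C)(C(C)C)C(C)C)c32)cc1 | intermediate
27 | (1R,4R,5R)-isothiocineole | C[C@@H]1CC[C@@H]2C[C@H]1SC2(C)C | starting material
28 | 4-methoxybenzyl alcohol | COc1ccc(CO)cc1 | starting material
29 | (1R,4R,5R)-6-(4-methoxybenzyl)-4,7,7-trimethyl-6-thiabicyclo[3.2.1]octan-6-ium tetrafluoroborate (exo S-benzyl) | C[C@@H]1CC[C@@H]2C[C@H]1[S@@+](Cc1ccc(OC)cc1)C2(C)C.F[B-](F)(F)F | intermediate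
30 | ring o-quinone methide from 26 (C4=O, C4a=C5; not isolated) | COc1ccc([C@@H]2CC3=C(I)C(OCc4ccccc4)=CC(=O)C3=Cc3cc(OC)cc(O[Si](C(C)C)(C(C)C)C(C)C)c32)cc1 | intermediate
31 | west-furan iodide: trans-(2S,3S)-2-(4-methoxyphenyl)-2,3-dihydrobenzofuran built on ring A with C3 in the seven-membered ring; methine (S); ring A with OBn and I; ring B with OMe and OSi(i-Pr)3 | COc1ccc([C@@H]2Cc3c4c(cc(OCc5ccccc5)c3I)O[C@H](c3ccc(OC)cc3)[C@H]4c3cc(OC)cc(O[Si](C(C)C)(C(C)C)C(C)C)c32)cc1 | intermediate
32 | 3,5-dimethoxybenzaldehyde | COc1cc(C=O)cc(OC)c1 | starting material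
33 | arylmagnesium chloride from 31, MgCl in place of iodine (not isolated) | COc1ccc([C@@H]2Cc3c4c(cc(OCc5ccccc5)c3[Mg]Cl)O[C@H](c3ccc(OC)cc3)[C@H]4c3cc(OC)cc(O[Si](C(C)C)(C(C)C)C(C)C)c32)cc1 | intermediate
34 | east benzhydrol: 31 with CH(OH)(3,5-dimethoxyphenyl) in place of iodine (both epimers; not isolated) | COc1ccc([C@@H]2Cc3c4c(cc(OCc5ccccc5)c3C(O)c3cc(OC)cc(OC)c3)O[C@H](c3ccc(OC)cc3)[C@H]4c3cc(OC)cc(O[Si](C(C)C)(C(C)C)C(C)C)c32)cc1 | intermediate
35 | east sulfone benzyl ether: 31 with CH(3,5-dimethoxyphenyl)(4-methylbenzenesulfonyl) in place of iodine (both epimers) | COc1ccc([C@@H]2Cc3c4c(cc(OCc5ccccc5)c3C(c3cc(OC)cc(OC)c3)S(=O)(=O)c3ccc(C)cc3)O[C@H](c3ccc(OC)cc3)[C@H]4c3cc(OC)cc(O[Si](C(C)C)(C(C)C)C(C)C)c32)cc1 | intermediate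
36 | east sulfone phenol: 35 with OH in place of OBn | COc1ccc([C@@H]2Cc3c4c(cc(O)c3C(c3cc(OC)cc(OC)c3)S(=O)(=O)c3ccc(C)cc3)O[C@H](c3ccc(OC)cc3)[C@H]4c3cc(OC)cc(O[Si](C(C)C)(C(C)C)C(C)C)c32)cc1 | intermediate
37 | (1S,4S,5S)-isothiocineole | C[C@H]1CC[C@H]2C[C@@H]1SC2(C)C | starting material
38 | (1S,4S,5S)-6-(4-methoxybenzyl)-4,7,7-trimethyl-6-thiabicyclo[3.2.1]octan-6-ium tetrafluoroborate (exo S-benzyl) | C[C@H]1CC[C@H]2C[C@@H]1[S@+](Cc1ccc(OC)cc1)C2(C)C.F[B-](F)(F)F | intermediate
39 | exocyclic o-quinone methide from 36 (ring-A C=O next to C=CH(3,5-dimethoxyphenyl); not isolated) | COc1ccc([C@@H]2CC3=C4C(=CC(=O)C3=Cc3cc(OC)cc(OC)c3)O[C@H](c3ccc(OC)cc3)[C@H]4c3cc(OC)cc(O[Si](C(C)C)(C(C)C)C(C)C)c32)cc1 | intermediate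
40 | target as its hexamethyl ether with the ring-B oxygen next to the methine-bearing fusion carbon as the triisopropylsilyl ether (methine S; west furan 2S,3S; east furan 2R,3R) | COc1ccc([C@@H]2Cc3c4c(cc5c3[C@@H](c3cc(OC)cc(OC)c3)[C@H](c3ccc(OC)cc3)O5)O[C@H](c3ccc(OC)cc3)[C@H]4c3cc(OC)cc(O[Si](C(C)C)(C(C)C)C(C)C)c32)cc1 | intermediate
41 | hexamethyl ether of the target with that ring-B phenol free | COc1ccc([C@@H]2Cc3c4c(cc5c3[C@@H](c3cc(OC)cc(OC)c3)[C@H](c3ccc(OC)cc3)O5)O[C@H](c3ccc(OC)cc3)[C@H]4c3cc(OC)cc(O)c32)cc1 | intermediate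
42 | CNP0136963.1 (methine S; west furan 2S,3S; east furan 2R,3R) | Oc1ccc([C@@H]2Cc3c4c(cc5c3[C@@H](c3cc(O)cc(O)c3)[C@H](c3ccc(O)cc3)O5)O[C@H](c3ccc(O)cc3)[C@H]4c3cc(O)cc(O)c32)cc1 | target

**Step count**

Total step count: 22. Longest linear sequence: 19 (steps 1–8, 10–14, 16–18, 20–22); steps 9, 15 and 19 are side steps.

**Steps most likely to fail, with fallbacks**

Step 12. The silyl ynol ether may be consumed by silyl migration to a ketene or by oligomerisation before it reaches the pyrone, or the 4-methoxypyrone may be too electron-rich for it even with the 6-aroyl group. The fallback keeps the pyrone–alkyne disconnection but carries the ring-B oxygen as silicon on a thermally robust alkyne and oxidises it after the ring is made. It sets out from 13 and returns at 23: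
- 13 is C-silylated with LiN(SiMe3)2 and benzylchlorodimethylsilane to the alkynylsilane F1.
- Iodine–magnesium exchange with i-PrMgCl·LiCl gives the arylmagnesium chloride F2, which adds to 18 to give the carbinol F3.
- MnO2 gives the ketone F4.
- Heating in o-dichlorobenzene at 180 °C (intramolecular pyrone–silylalkyne Diels–Alder reaction) gives, through the bridged lactone F5 and loss of CO2, the aryl silane F6.
- Tamao–Fleming oxidation (n-Bu4NF to the fluorosilane F7, then KF, KHCO3, H2O2 in THF–MeOH) gives the phenol F8.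
- i-Pr3SiOTf and 2,6-lutidine convert F8 into 23.

Step 20. Facial selectivity at the exocyclic quinone methide carbon rests on the chiral ylide alone and may be low or of the unexpected sense, and self-condensation of the quinone methide may compete with the bulky ylide. The fallback gives up reagent control and relies on separation. It sets out from 36 and returns at 40:
- 36 is annulated under the same base conditions with the small achiral ylide of (4-methoxybenzyl)dimethylsulfonium tetrafluoroborate F9 (from 28, dimethyl sulfide and HBF4·OEt2).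
- The trans-selective annulation should give 40 together with its east-furan (2S,3S) diastereomer F10.
- The two are diastereomers because of the three fixed centres and are separated by chromatography.

Step 16. Addition of the bulky ylide to the hindered, ring-embedded quinone methide may be slow, or the facial selectivity with respect to the methine may be poor. The fallback builds the west furan stepwise under thermodynamic control. It sets out from 24 and returns at 31:
- Excess 4-methoxybenzylmagnesium chloride adds to the ketone of 24 to give the tertiary alcohol F11.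
- Catalytic p-toluenesulfonic acid in CH2Cl2 dehydrates it to the 2-hydroxystilbene F12.
- The same acid closes the ring by protonation at the ring carbon and capture of the 4-methoxybenzylic cation by the phenol, a known cyclisation of 2-hydroxystilbenes.
- Ring opening and closure are reversible, so the trans furan with the more stable configuration at the ring carbon should accumulate as 31; any epimer is removed by chromatography.

**Further compounds**

F1 | step 12 | (3S)-4-[3,5-bis(benzyloxy)-2,6-diiodophenyl]-1-[benzyl(dimethyl)silyl]-3-(4-methoxyphenyl)but-1-yne | COc1ccc([C@@H](C#C[Si](C)(C)Cc2ccccc2)Cc2c(I)c(OCc3ccccc3)cc(OCc3ccccc3)c2I)cc1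
F2 | step 12 | arylmagnesium chloride from F1, MgCl in place of one iodine | COc1ccc([C@@H](C#C[Si](C)(C)Cc2ccccc2)Cc2c(I)c(OCc3ccccc3)cc(OCc3ccccc3)c2[Mg]Cl)cc1
F3 | step 12 | carbinol, the analogue of 20 with benzyl(dimethyl)silyl in place of triisopropylsilyloxy on the alkyne | COc1ccc([C@@H](C#C[Si](C)(C)Cc2ccccc2)Cc2c(I)c(OCc3ccccc3)cc(OCc3ccccc3)c2C(O)C2=CC(OC)=CC(=O)O2)cc1
F4 | step 12 | ketone, the analogue of 21 with benzyl(dimethyl)silyl on the alkyne | COc1ccc([C@@H](C#C[Si](C)(C)Cc2ccccc2)Cc2c(I)c(OCc3ccccc3)cc(OCc3ccccc3)c2C(=O)C2=CC(OC)=CC(=O)O2)cc1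
F5 | step 12 | bridged lactone, the analogue of 22 with benzyl(dimethyl)silyl on the alkene carbon | COc1ccc([C@@H]2Cc3c(I)c(OCc4ccccc4)cc(OCc4ccccc4)c3C(=O)C34OC(=O)C(C(OC)=C3)C([Si](C)(C)Cc3ccccc3)=C24)cc1
F6 | step 12 | (10S)-9-[benzyl(dimethyl)silyl]-2,4-bis(benzyloxy)-1-iodo-7-methoxy-10-(4-methoxyphenyl)-10,11-dihydro-5H-dibenzo[a,d]cyclohepten-5-one | COc1ccc([C@@H]2Cc3c(I)c(OCc4ccccc4)cc(OCc4ccccc4)c3C(=O)c3cc(OC)cc([Si](C)(C)Cc4ccccc4)c32)cc1
F7 | step 12 | the 9-[fluoro(dimethyl)silyl] analogue of F6 | COc1ccc([C@@H]2Cc3c(I)c(OCc4ccccc4)cc(OCc4ccccc4)c3C(=O)c3cc(OC)cc([Si](C)(C)F)c32)cc1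
F8 | step 12 | (10S)-2,4-bis(benzyloxy)-9-hydroxy-1-iodo-7-methoxy-10-(4-methoxyphenyl)-10,11-dihydro-5H-dibenzo[a,d]cyclohepten-5-one | COc1ccc([C@@H]2Cc3c(I)c(OCc4ccccc4)cc(OCc4ccccc4)c3C(=O)c3cc(OC)cc(O)c32)cc1
F9 | step 20 | (4-methoxybenzyl)dimethylsulfonium tetrafluoroborate | COc1ccc(C[S+](C)C)cc1.F[B-](F)(F)F
F10 | step 20 | diastereomer of 40 with the east furan (2S,3S) | COc1ccc([C@@H]2Cc3c4c(cc5c3[C@H](c3cc(OC)cc(OC)c3)[C@@H](c3ccc(OC)cc3)O5)O[C@H](c3ccc(OC)cc3)[C@H]4c3cc(OC)cc(O[Si](C(C)C)(C(C)C)C(C)C)c32)cc1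
F11 | step 16 | (10S)-2-(benzyloxy)-1-iodo-7-methoxy-5-(4-methoxybenzyl)-10-(4-methoxyphenyl)-9-[(triisopropylsilyl)oxy]-10,11-dihydro-5H-dibenzo[a,d]cycloheptene-4,5-diol (both C5 epimers) | COc1ccc([C@@H]2Cc3c(I)c(OCc4ccccc4)cc(O)c3C(O)(Cc3ccc(OC)cc3)c3cc(OC)cc(O[Si](C(C)C)(C(C)C)C(C)C)c32)cc1
F12 | step 16 | (10S)-2-(benzyloxy)-1-iodo-7-methoxy-5-(4-methoxybenzylidene)-10-(4-methoxyphenyl)-9-[(triisopropylsilyl)oxy]-10,11-dihydro-5H-dibenzo[a,d]cyclohepten-4-ol | COc1ccc([C@@H]2Cc3c(I)c(OCc4ccccc4)cc(O)c3C(=Cc3ccc(OC)cc3)c3cc(OC)cc(O[Si](C(C)C)(C(C)C)C(C)C)c32)cc1
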